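**Remarks on the chemistry**

- Numbering: ring carbons C1–C6 as in the target (C1 quaternary, C2 benzoate-bearing, C3 hydroxyl-bearing, C4=C5, C6 the oxirane CH); C7 is the exocyclic CH2. O1, O2, O3 and O7 are the oxygens on the carbon of the same number; O1 ends as the oxirane oxygen.
- Assumption: the sense of induction of the chiral bis(amidine) salt on this substrate class cannot be predicted. The catalyst antipode that furnishes (3aR,7S,7aS)-12 is the one used.
- Structure check: in 12 the carbonate spans O1 and O2 on one face, iodine on C3 is trans to O2, and C1 and C2 have the spatial arrangement needed in 18. No correction is required.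
- Precursor design: 8 keeps the O7 benzoate. It stops the primary hydroxyl from capturing 9, its neutral carbonyl is a much weaker nucleophile than an anionic hydrogen carbonate, and it is solvolysed together with the carbonate in step 7 at no cost in steps, because O7 and O2 are benzoylated together in step 9. A silyl ether on O7 would survive step 7 but would add a final selective acylation.

## Structural features

The target is one carbocycle, a cyclohexene (C1–C6, C4=C5), cis-fused to an oxirane across C1–C6, with a benzoyloxymethyl arm (C7) on C1. Four stereocentres stand in a row, C6–C1–C2–C3. C1 is quaternary, and the oxirane oxygen, the C2 benzoate and the C3 hydroxyl all lie on one face, with C7 on the other. The oxirane is allylic at C6 and opens under acid. The C2 benzoate is cis-vicinal to the free C3 hydroxyl and can migrate under base. Every diene intermediate on the way can aromatise by loss of water. The real difficulty is threefold: absolute configuration at a quaternary C1 with no hydrogen and no handle, an oxirane on the same face as two more oxygens, and a benzoate on O2 but none on the cis O3. The key step uses the fact that, once the O1–C6 bond is removed, C1 is the carbinol carbon of a mirror-symmetric cyclohexa-2,5-dien-1-ol whose arms C2=C3 and C6=C5 are enantiotopic. Because O2 is cis to O1, a one-carbon tether on O1 can deliver oxygen to C2 of one arm and set C1 and C2 together.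

## Logic of the disconnections

**18 to 17.** The O3–Si bond is cut. O3 stays masked until the end because that is the only way to hold a benzoate on O2 and none on the cis O3. The gain is small, but the ester pattern is fixed. The forward step needs near-neutral fluoride so that the ester does not migrate and the oxirane is not opened.

**17 to 16.** The oxirane bond O1–C6 is cut, the C4–O3 bond is re-formed and the alkene moves from C4=C5 to C5=C6. This puts the epoxide where a hydroxyl on C2 can deliver it, and leaves C1 as a plain tertiary alcohol. The forward step must be an allylic (SN2′) closure of O1 onto C6 on its own face, with a silyl group capturing O3.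

**16 to 15 to 14.** The ester C–O bonds on O7 and O2 are cut, then the two epoxide C–O bonds at C3 and C4. This leads to a diene triol with only two stereocentres. The forward epoxidation must choose C3=C4 over C5=C6 and the face of O2; the acylation must spare the tertiary O1.

**14 to 13 to 12.** The triol is traced to the O1/O2 carbonate and O7 benzoate of 13, and H–I is added back across C3=C4 with iodine on C3. This gives 12, which has a single alkene and three defined stereocentres. The forward step needs an anti elimination that can only go toward C4, then solvolysis of the acyl groups.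

**12 to 8, 9 and 10.** The C2–O bond, the C3–I bond and the O1–C(carbonyl) bond are cut. All stereocentres vanish and an achiral dienol remains. The forward step must tell two enantiotopic alkenes apart while the tether fixes the relative configuration.

**8 to 6 and 7.** The ester C–O bond on O7 is cut. The forward step is a primary-selective acylation in the presence of a tertiary, doubly allylic alcohol that must not ionise.

**6 to 5 to 3.** The C7 alcohol is traced to an ester, and the C1–O1 bond is cut to the enolate 4 of 3. The forward steps are a hydride reduction and an electrophilic hydroxylation that must occur at C1 without oxidising the diene to an arene.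

**3 to 2 to 1.** The O–CH3 bond and the two ring C–H bonds at C1 and C4 are cut. This reaches a commodity arene. The forward steps are a dissolving-metal reduction and an acid-free esterification.

## Other disconnections considered

**Alternative 1:** The cut is the oxirane C1–O bond together with functionalisation of C7, leading back to the exocyclic methylene alcohol A1 (C1=C7, free C6 hydroxyl, arylmethyl ether on O2, silyl ether on O3).

- Forward key step: an electrophilic iodine source such as 10 would form the iodonium ion on C1=C7, and the C6 hydroxyl would open it at the tertiary carbon C1 in a 3-exo closure to the iodomethyl oxirane A2.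
- In favour: the oxirane would be made directly in its final place, with a leaving group on C7 for the benzoate. On this point Alternative 1 is the better plan, since no later epoxide migration is needed. The cis fusion at C1 would be enforced by the ring, which is equal to the tether control of the chosen plan.
- Against: three-membered ring closure onto an iodonium ion is rare and likely reversible. The ring alkene C4=C5 competes for iodine. Displacing a neopentyl-type iodide next to a quaternary oxirane carbon would be slow and open to rearrangement. A1 already holds three stereocentres (C2, C3, C6), so the problem of absolute configuration is only moved into its preparation.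
- Comparison: after A2 about four steps would remain, similar to the five of the chosen plan, but A1 would need far more steps than the five to 8. Mechanistically Alternative 1 relays existing stereocentres, whereas the chosen plan creates them from an achiral diene.

**Alternative 2:** The cut is both C–O bonds at C1 and C2, back to the aromatic acid 1.

- Forward key step: whole cells expressing benzoate 1,2-dioxygenase would add O2 across the ipso and ortho carbons of 1 to give the cis-diol acid A3. No ring closes.
- In favour: this is a known biotransformation. It would set C1 and C2 in the spatial arrangement of 14 in one step. Esterification and hydride reduction would then reach 14, and steps 8 to 11 would apply unchanged.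
- Against: it needs fermentation with a blocked mutant strain and isolation of a water-soluble, acid-labile diol acid from dilute broth. Only one enantiomeric series is accessible, though it is the right one here. The carboxyl must be reduced to CH2OH.
- Comparison: Alternative 2 is the better plan in step economy (14 in about three steps instead of seven) and in certainty of absolute configuration. It is equal in the endgame. The chosen plan has the edge only in being purely chemical, in giving either enantiomer by choice of catalyst, and in avoiding the diol acid.

**Alternative 3:** The cut is C1–C6 and C2–C3 in a Diels–Alder sense, giving the diene A4 and the dienophile A5.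

- Forward key step: a chiral oxazaborolidinium Lewis acid would activate the formyl group of A5, and A4 would add with the formyl group exo to give the all-cis adduct A6.
- In favour: it is convergent. One step would build the ring and four contiguous stereocentres, the quaternary C1 included, with every oxygen already in place. In convergence and stereocentres per step Alternative 3 is the better plan. It is equal in that one catalytic step carries the absolute configuration.
- Against: A4 is a sluggish diene and A5 a trisubstituted, doubly oxygenated dienophile. The all-cis topicity depends on exo-formyl selectivity. The strong Lewis acid could ionise the allylic acetates of A6.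
- The endgame is the main weakness. The aldehyde must be reduced and a benzoyl group moved from O1 to O7. The two allylic acetates must be told apart, and one removed beside two benzoates. The C6 oxygen is cis to O1, so direct SN2 closure of the oxirane is impossible; a net-retention substitution (for example through a zerovalent palladium allyl complex) or a double inversion would be needed.
- Comparison: more steps would probably follow A6 than the five that follow 12, and with less secure selectivity.

Key step: step 6

## Route

Step 1
Reactants: 1 benzoic acid
Product: 2 cyclohexa-2,5-diene-1-carboxylic acid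
Conditions: Na, NH3(l), EtOH, −78 → −33 °C; NH4Cl; aq. HCl (pH 2), 0 °C
Reagents that add atoms: none
Why: Birch reduction: the carboxylate stabilises negative charge at the ipso carbon, so protonation occurs at ipso and para and the unconjugated 2,5-diene results; no stereocentre is formed.

Step 2
Reactants: 2 cyclohexa-2,5-diene-1-carboxylic acid
Product: 3 methyl cyclohexa-2,5-diene-1-carboxylate
Conditions: MeI, KHCO3, DMF, rt
Reagents that add atoms: iodomethane, CI
Why: SN2 O-methylation of the carboxylate without acid; KHCO3 is too weak a base to remove the doubly allylic C1–H, so the diene should neither move into conjugation nor aromatise.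

Step 3
Reactants: 3 methyl cyclohexa-2,5-diene-1-carboxylate
Product: 5 methyl 1-hydroxycyclohexa-2,5-diene-1-carboxylate, via potassium dienolate 4 (not isolated)
Conditions: KN(SiMe3)2, THF, −78 °C; 2-(phenylsulfonyl)-3-phenyloxaziridine, −78 °C; aq. NH4Cl
Reagents that add atoms: 2-(phenylsulfonyl)-3-phenyloxaziridine, O=S(=O)(c1ccccc1)N1OC1c1ccccc1
Why: Enolate α-hydroxylation by oxygen transfer from an N-sulfonyloxaziridine: the cross-conjugated dienolate 4 reacts at C1, as it does in Birch reduction–alkylation chemistry, and the potassium counter-ion disfavours addition to the sulfonimine by-product. The product is achiral, and the ester group disfavours ionisation of the new tertiary, doubly allylic C1–O bond.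

Step 4
Reactants: 5 methyl 1-hydroxycyclohexa-2,5-diene-1-carboxylate
Product: 6 1-(hydroxymethyl)cyclohexa-2,5-dien-1-ol
Conditions: LiAlH4, Et2O, 0 °C; H2O, aq. NaOH
Reagents that add atoms: none
Why: Hydride reduction of the ester to the primary alcohol; isolated alkenes are inert to LiAlH4, and the alkaline work-up avoids the acid that would ionise the doubly allylic tertiary alcohol.

Step 5
Reactants: 6 1-(hydroxymethyl)cyclohexa-2,5-dien-1-ol; 7 benzoyl chloride
Product: 8 (1-hydroxycyclohexa-2,5-dien-1-yl)methyl benzoate
Conditions: 7 (1.05 equiv), Et3N, DMAP (cat.), CH2Cl2, −20 °C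
Reagents that add atoms: benzoyl chloride (7), O=C(Cl)c1ccccc1
Why: Nucleophile-catalysed acylation, selective for the primary hydroxyl because the tertiary one is far more hindered; the benzoate blocks O7 so that only O1 can capture 9 in step 6.

Step 6
Reactants: 8 (1-hydroxycyclohexa-2,5-dien-1-yl)methyl benzoate; 9 carbon dioxide; 10 N-iodosuccinimide
Product: 12 [(3aR,7S,7aS)-7-iodo-2-oxo-3a,6,7,7a-tetrahydro-1,3-benzodioxol-3a-yl]methyl benzoate (cis-fused carbonate on O1 and O2; iodine on C3 trans to O2), via hydrogen carbonate 11 (not isolated)
Conditions: 9 (1 atm), 10 (1.2 equiv), threo-N,N′-bis[4-(pyrrolidin-1-yl)quinolin-2-yl]-1,2-diphenylethane-1,2-diamine·HN(SO2CF3)2 (1:1 salt, 10 mol%; enantiomer chosen for the C1 configuration of 12), 4 Å MS, PhMe, −20 °C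
Reagents that add atoms: carbon dioxide (9), O=C=O; N-iodosuccinimide (10), O=C1CCC(=O)N1I
Why: Proposed new method: the tertiary alcohol of 8 adds to 9 and the free amidine of the catalyst deprotonates the carbonic half-ester to the ion-paired hydrogen carbonate 11 while the amidinium N–H activates 10; an iodonium ion then forms on one alkene and is opened from the back by the carbonate oxygen, the closest known reaction types being catalytic enantioselective CO2 capture with iodocyclisation of unsaturated alcohols to cyclic carbonates and asymmetric halocyclisations that desymmetrise cyclohexa-1,4-dienes. The only ring closed is the 1,3-dioxolan-2-one, by 5-exo attack at C2; 6-endo attack at C3 would need a strained bridged six-membered carbonate. C1 becomes stereogenic through the catalyst's choice between the enantiotopic arms C2=C3 and C6=C5, the only element of absolute control. C2 is fixed relative to C1 by the one-carbon tether, which can only span a cis ring fusion. C3 is fixed by anti opening of the iodonium ion, which places iodine trans to O2. The step needs selection of one alkene (catalyst), of C2 over C3 (ring size) and of the anionic hydrogen carbonate over the neutral O7 ester carbonyl as nucleophile (charge, and the benzoate keeps 9 off the primary oxygen). Ionisation of the doubly allylic C1–O bond should be held back by the low temperature, the buffered acid–base catalyst and the sieves.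

Step 7
Reactants: 12 [(3aR,7S,7aS)-7-iodo-2-oxo-3a,6,7,7a-tetrahydro-1,3-benzodioxol-3a-yl]methyl benzoate
Product: 14 (1R,2R)-1-(hydroxymethyl)cyclohexa-3,5-diene-1,2-diol, via diene carbonate 13 (not isolated)
Conditions: DBU, THF, 50 °C; then K2CO3 (0.3 equiv), MeOH, 0 °C → rt (one pot)
Reagents that add atoms: none
Why: Anti E2 dehydroiodination: the only hydrogen anti-periplanar to the C3 iodide is on C4 (the C2 hydrogen is syn), so only the conjugated C3=C4–C5=C6 diene 13 can form. Base-catalysed transesterification with methanol then removes the carbonate and the benzoate; C1 and C2 are not touched.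

Step 8
Reactants: 14 (1R,2R)-1-(hydroxymethyl)cyclohexa-3,5-diene-1,2-diol
Product: 15 (1S,2R,3R,6R)-3-(hydroxymethyl)-7-oxabicyclo[4.1.0]hept-4-ene-2,3-diol (3,4-epoxide cis to O2)
Conditions: mCPBA, NaHCO3, EtOAc, 0 °C → rt
Reagents that add atoms: 3-chloroperoxybenzoic acid, O=C(OO)c1cccc(Cl)c1
Why: Hydroxyl-directed peracid epoxidation: the secondary allylic O2–H hydrogen-bonds the peracid and delivers oxygen to the adjacent C3=C4 on its own face, which sets C3 and C4 cis to O2. C5=C6 is flanked by the quaternary C1, and the same site and face selectivity is known for the 1-carboxylate analogue of 14.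

Step 9
Reactants: 15 (1S,2R,3R,6R)-3-(hydroxymethyl)-7-oxabicyclo[4.1.0]hept-4-ene-2,3-diol; 7 benzoyl chloride
Product: 16 [(1R,2R,3R,6R)-2-(benzoyloxy)-3-hydroxy-7-oxabicyclo[4.1.0]hept-4-en-3-yl]methyl benzoate
Conditions: 7 (2.3 equiv), pyridine, DMAP (cat.), CH2Cl2, 0 °C
Reagents that add atoms: benzoyl chloride (7), O=C(Cl)c1ccccc1
Why: Nucleophile-catalysed acylation: primary O7 and secondary O2 are benzoylated, the tertiary O1–H is too hindered, and the epoxide is inert to the basic medium at 0 °C.

Step 10
Reactants: 16 [(1R,2R,3R,6R)-2-(benzoyloxy)-3-hydroxy-7-oxabicyclo[4.1.0]hept-4-en-3-yl]methyl benzoate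
Product: 17 [(1S,2R,3R,6S)-2-(benzoyloxy)-3-[(tert-butyldimethylsilyl)oxy]-7-oxabicyclo[4.1.0]hept-4-en-1-yl]methyl benzoate
Conditions: t-BuMe2SiOTf (3 equiv), Et3N, CH2Cl2, −78 → 0 °C
Reagents that add atoms: tert-butyldimethylsilyl trifluoromethanesulfonate, CC(C)(C)[Si](C)(C)OS(=O)(=O)C(F)(F)F
Why: Silyl-triflate-induced allylic (SN2′) epoxide transposition, a reaction type known for the closely related syn-3,4-epoxide of a 1-(methoxycarbonyl)cyclohex-5-ene-1,2-diol: silylation of the epoxide oxygen turns C4–O into a leaving group, O1 bonds to C6 as the π bond moves to C4=C5, and the silyl group stays on O3. C6 is set by the tether (O1 can reach C6 only on the face it occupies), and C3 keeps its configuration because its C–O bond is never broken.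

Step 11
Reactants: 17 [(1S,2R,3R,6S)-2-(benzoyloxy)-3-[(tert-butyldimethylsilyl)oxy]-7-oxabicyclo[4.1.0]hept-4-en-1-yl]methyl benzoate
Product: 18 [(1S,2R,3R,6S)-2-(benzoyloxy)-3-hydroxy-7-oxabicyclo[4.1.0]hept-4-en-1-yl]methyl benzoate
Conditions: Bu4NF, AcOH, THF, 0 °C → rt
Reagents that add atoms: none
Why: Fluoride-induced cleavage of the silyl ether; acetic acid buffers the alkoxide so that the C2 benzoate should not migrate to the cis O3 and the allylic oxirane should not be opened.

## Compound list

1 | benzoic acid | OC(=O)c1ccccc1 | starting material
2 | cyclohexa-2,5-diene-1-carboxylic acid | OC(=O)C1C=CCC=C1 | intermediate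
3 | methyl cyclohexa-2,5-diene-1-carboxylate | COC(=O)C1C=CCC=C1 | intermediate
4 | potassium dienolate of 3, potassium (cyclohexa-2,5-dien-1-ylidene)(methoxy)methanolate (not isolated) | COC([O-])=C1C=CCC=C1.[K+] | intermediate
5 | methyl 1-hydroxycyclohexa-2,5-diene-1-carboxylate | COC(=O)C1(O)C=CCC=C1 | intermediate
6 | 1-(hydroxymethyl)cyclohexa-2,5-dien-1-ol | OCC1(O)C=CCC=C1 | intermediate
7 | benzoyl chloride | O=C(Cl)c1ccccc1 | starting material
8 | (1-hydroxycyclohexa-2,5-dien-1-yl)methyl benzoate | O=C(OCC1(O)C=CCC=C1)c1ccccc1 | intermediate
9 | carbon dioxide | O=C=O | starting material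
10 | N-iodosuccinimide | O=C1CCC(=O)N1I | starting material
11 | [1-(benzoyloxymethyl)cyclohexa-2,5-dien-1-yl] hydrogen carbonate, present as its amidinium salt (not isolated) | O=C(OCC1(OC(=O)O)C=CCC=C1)c1ccccc1 | intermediate
12 | [(3aR,7S,7aS)-7-iodo-2-oxo-3a,6,7,7a-tetrahydro-1,3-benzodioxol-3a-yl]methyl benzoate | O=C(OC[C@]12C=CC[C@H](I)[C@H]1OC(=O)O2)c1ccccc1 | intermediate
13 | [(3aR,7aR)-2-oxo-3a,7a-dihydro-1,3-benzodioxol-3a-yl]methyl benzoate (not isolated) | O=C(OC[C@]12C=CC=C[C@H]1OC(=O)O2)c1ccccc1 | intermediate
14 | (1R,2R)-1-(hydroxymethyl)cyclohexa-3,5-diene-1,2-diol | OC[C@]1(O)C=CC=C[C@H]1O | intermediate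
15 | (1S,2R,3R,6R)-3-(hydroxymethyl)-7-oxabicyclo[4.1.0]hept-4-ene-2,3-diol | OC[C@]1(O)C=C[C@H]2O[C@H]2[C@H]1O | intermediate
16 | [(1R,2R,3R,6R)-2-(benzoyloxy)-3-hydroxy-7-oxabicyclo[4.1.0]hept-4-en-3-yl]methyl benzoate | O=C(OC[C@]1(O)C=C[C@H]2O[C@H]2[C@H]1OC(=O)c1ccccc1)c1ccccc1 | intermediate
17 | [(1S,2R,3R,6S)-2-(benzoyloxy)-3-[(tert-butyldimethylsilyl)oxy]-7-oxabicyclo[4.1.0]hept-4-en-1-yl]methyl benzoate | O=C(OC[C@]12O[C@H]1C=C[C@@H](O[Si](C)(C)C(C)(C)C)[C@H]2OC(=O)c1ccccc1)c1ccccc1 | intermediate
18 | [(1S,2R,3R,6S)-2-(benzoyloxy)-3-hydroxy-7-oxabicyclo[4.1.0]hept-4-en-1-yl]methyl benzoate | O=C(OC[C@]12O[C@H]1C=C[C@@H](O)[C@H]2OC(=O)c1ccccc1)c1ccccc1 | target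

## Step count and least certain steps

Total step count: 11. Longest linear sequence: 11 steps (1 to 18); the route is fully linear, with 7, 9 and 10 purchased.

**Step 6 (key step, bears the label "Proposed new method:").**
- What may go wrong: too little of the hindered tertiary alcohol may be carbonated, so that uncatalysed pathways take over. These are participation of the O7 ester carbonyl in opening the iodonium ion, and ionisation of the doubly allylic C1–O bond followed by aromatisation. Discrimination between the two alkenes may also be weak, because the groups on C1 that the catalyst can hold lie in the mirror plane of the substrate.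
- Fallback (known chemistry; sets out from 1, returns at 14): whole cells of a Ralstonia eutropha strain blocked in the diol dehydrogenase oxidise 1 to (1S,2R)-1,2-dihydroxycyclohexa-3,5-diene-1-carboxylic acid F1 (identical with A3). Me3SiCHN2 in MeOH/PhMe gives methyl (1S,2R)-1,2-dihydroxycyclohexa-3,5-diene-1-carboxylate F2. LiBH4 in THF at 0 °C reduces the α-hydroxy ester to 14, whose C1 and C2 have the required arrangement. Steps 8 to 11 follow unchanged.

**Step 3.**
- What may go wrong: oxidative aromatisation of the dienolate by electron transfer to the oxaziridine, addition of the enolate to the sulfonimine by-product, or attack at the ring termini of the pentadienyl system instead of C1.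
- Fallback (sets out from 3 through 4, returns at 5): 4 is trapped with Me3SiCl as the silyl ketene acetal [(cyclohexa-2,5-dien-1-ylidene)(methoxy)methoxy]trimethylsilane F3. Dimethyldioxirane in acetone at −78 °C epoxidises only the electron-rich ketene acetal double bond, and silyl migration (Rubottom oxidation) gives methyl 1-(trimethylsilyloxy)cyclohexa-2,5-diene-1-carboxylate F4. Bu4NF buffered with AcOH removes the silyl group to give 5.

**Step 8.**
- What may go wrong: poor site and face selectivity, because O1–H and O7–H can also guide the peracid to C5=C6; over-oxidation of the second alkene; acid-promoted dehydration of the diene diol; and losses in handling a very polar triol.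
- Fallback (sets out from 14, returns at 16): 7 (1.0 equiv) with 2,4,6-collidine in CH2Cl2 at −40 °C acylates only the primary hydroxyl to [(1R,6R)-1,6-dihydroxycyclohexa-2,4-dien-1-yl]methyl benzoate F5. VO(acac)2 (cat.) with t-BuOOH in CH2Cl2 at 0 °C epoxidises C3=C4 through the vanadate ester of the less hindered secondary O2 under neutral conditions to [(1S,2R,3R,6R)-2,3-dihydroxy-7-oxabicyclo[4.1.0]hept-4-en-3-yl]methyl benzoate F6. Acylation of O2 with 7, pyridine and DMAP gives 16.

**Step 10.**
- What may go wrong: capture of the developing allyl cation at C6 or C4 by an ester carbonyl (six-membered participation from the O7 or O2 benzoate), silylation of O1 without migration of the epoxide, or renewed ionisation of the allylic oxirane of the product by excess silyl triflate.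
- Fallback (known chemistry; sets out from 16, returns at 17): sodium phenylselenide, from (PhSe)2 and NaBH4 in EtOH, opens the vinyl epoxide at the allylic C4 with inversion to [(1R,4S,5S,6R)-6-(benzoyloxy)-1,5-dihydroxy-4-(phenylselanyl)cyclohex-2-en-1-yl]methyl benzoate F7. t-BuMe2SiCl and imidazole in DMF silylate the secondary O3 to [(1R,4S,5S,6R)-6-(benzoyloxy)-5-[(tert-butyldimethylsilyl)oxy]-1-hydroxy-4-(phenylselanyl)cyclohex-2-en-1-yl]methyl benzoate F8. H2O2 and pyridine in CH2Cl2 give the allyl selenoxide, whose [2,3]-sigmatropic shift places oxygen on C6 on the face that selenium occupied, trans to O1; cleavage of the selenenate gives [(1S,2R,5R,6R)-6-(benzoyloxy)-5-[(tert-butyldimethylsilyl)oxy]-1,2-dihydroxycyclohex-3-en-1-yl]methyl benzoate F9. MeSO2Cl and Et3N at −20 °C give the secondary allylic mesylate [(1R,2R,5R,6R)-6-(benzoyloxy)-5-[(tert-butyldimethylsilyl)oxy]-1-hydroxy-2-(methanesulfonyloxy)cyclohex-3-en-1-yl]methyl benzoate F10. DBU then lets O1 displace the mesylate with inversion at C6, closing the oxirane of 17.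

## Further compounds

F1 | step 6 | (1S,2R)-1,2-dihydroxycyclohexa-3,5-diene-1-carboxylic acid (identical with A3) | OC(=O)[C@]1(O)C=CC=C[C@H]1O
F2 | step 6 | methyl (1S,2R)-1,2-dihydroxycyclohexa-3,5-diene-1-carboxylate | COC(=O)[C@]1(O)C=CC=C[C@H]1O
F3 | step 3 | [(cyclohexa-2,5-dien-1-ylidene)(methoxy)methoxy]trimethylsilane | COC(O[Si](C)(C)C)=C1C=CCC=C1
F4 | step 3 | methyl 1-(trimethylsilyloxy)cyclohexa-2,5-diene-1-carboxylate | COC(=O)C1(O[Si](C)(C)C)C=CCC=C1
F5 | step 8 | [(1R,6R)-1,6-dihydroxycyclohexa-2,4-dien-1-yl]methyl benzoate | O=C(OC[C@]1(O)C=CC=C[C@H]1O)c1ccccc1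
F6 | step 8 | [(1S,2R,3R,6R)-2,3-dihydroxy-7-oxabicyclo[4.1.0]hept-4-en-3-yl]methyl benzoate | O=C(OC[C@]1(O)C=C[C@H]2O[C@H]2[C@H]1O)c1ccccc1
F7 | step 10 | [(1R,4S,5S,6R)-6-(benzoyloxy)-1,5-dihydroxy-4-(phenylselanyl)cyclohex-2-en-1-yl]methyl benzoate | O=C(OC[C@]1(O)C=C[C@H]([Se]c2ccccc2)[C@@H](O)[C@H]1OC(=O)c1ccccc1)c1ccccc1
F8 | step 10 | [(1R,4S,5S,6R)-6-(benzoyloxy)-5-[(tert-butyldimethylsilyl)oxy]-1-hydroxy-4-(phenylselanyl)cyclohex-2-en-1-yl]methyl benzoate | O=C(OC[C@]1(O)C=C[C@H]([Se]c2ccccc2)[C@@H](O[Si](C)(C)C(C)(C)C)[C@H]1OC(=O)c1ccccc1)c1ccccc1
F9 | step 10 | [(1S,2R,5R,6R)-6-(benzoyloxy)-5-[(tert-butyldimethylsilyl)oxy]-1,2-dihydroxycyclohex-3-en-1-yl]methyl benzoate | O=C(OC[C@]1(O)[C@H](O)C=C[C@@H](O[Si](C)(C)C(C)(C)C)[C@H]1OC(=O)c1ccccc1)c1ccccc1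
F10 | step 10 | [(1R,2R,5R,6R)-6-(benzoyloxy)-5-[(tert-butyldimethylsilyl)oxy]-1-hydroxy-2-(methanesulfonyloxy)cyclohex-3-en-1-yl]methyl benzoate | O=C(OC[C@]1(O)[C@H](OS(C)(=O)=O)C=C[C@@H](O[Si](C)(C)C(C)(C)C)[C@H]1OC(=O)c1ccccc1)c1ccccc1
A1 | alternative 1 | (1S,4R,5S)-4-[(tert-butyldimethylsilyl)oxy]-5-[(4-methoxyphenyl)methoxy]-6-methylidenecyclohex-2-en-1-ol | C=C1[C@@H](O)C=C[C@@H](O[Si](C)(C)C(C)(C)C)[C@H]1OCc1ccc(OC)cc1
A2 | alternative 1 | tert-butyl{[(1S,2R,3R,6S)-1-(iodomethyl)-2-[(4-methoxyphenyl)methoxy]-7-oxabicyclo[4.1.0]hept-4-en-3-yl]oxy}dimethylsilane | IC[C@]12O[C@H]1C=C[C@@H](O[Si](C)(C)C(C)(C)C)[C@H]2OCc1ccc(OC)cc1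
A3 | alternative 2 | (1S,2R)-1,2-dihydroxycyclohexa-3,5-diene-1-carboxylic acid | OC(=O)[C@]1(O)C=CC=C[C@H]1O
A4 | alternative 3 | (1E,3E)-buta-1,3-diene-1,4-diyl diacetate | CC(=O)O/C=C/C=C/OC(C)=O
A5 | alternative 3 | (Z)-2,3-bis(benzoyloxy)prop-2-enal | O=C/C(OC(=O)c1ccccc1)=C/OC(=O)c1ccccc1
A6 | alternative 3 | all-cis 3,6-diacetoxy-1,2-bis(benzoyloxy)cyclohex-4-ene-1-carbaldehyde (absolute configuration as in the SMILES) | O=C[C@]1(OC(=O)c2ccccc2)[C@@H](OC(C)=O)C=C[C@@H](OC(C)=O)[C@H]1OC(=O)c1ccccc1
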